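# Proposed synthesis of CNP0209995.1 by a lactone enolate Claisen ring contraction

## Analysis of the target

The target 22 is a halimane-type diterpenoid diester built on a Δ1(10)-octalin. In diterpene numbering, used throughout, ring A is C1–C5 plus C10, ring B is C5–C10, and C9 carries a methyl group and the chain C11–C15. The chain ends in an (E)-trisubstituted allylic acetate (C13=C14, C15–OAc), and C4 carries a methyl group and a methyl ester.

There are four stereocenters in two adjacent pairs, separated by the sp2 carbon C10: C4 (S, quaternary) with C5 (R), and C8 (R) with C9 (S, quaternary). The C8 and C9 methyl groups are cis and the chain is trans to the C8 methyl. H5 lies on the same face as these two methyl groups, so the C4–C5 bond sits on the ring-B face opposite the C9 methyl. At C4 the ester is anti to H5 and the methyl is syn to it.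

Sensitive features are the trisubstituted C1=C10 bond (acid can move it to C5=C10 and erase C5), the allylic acetate, and two esters that must be told apart. The difficulty is the pair of quaternary carbons, each next to a tertiary stereocenter, with C4 neopentyl and next to the ring fusion, and the relay of configuration from C8/C9 to C4/C5 across the flat C10.

The route rests on one feature: the carboxyl-bearing C4 is bonded to C5, and C5 is allylic to C1=C10. This γ,δ-unsaturated acid is the product pattern of an ester enolate Claisen shift from an allylic C1–O ester. Because C1 and C4 are joined through C2–C3, that ester is a six-membered lactone.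

## Retrosynthetic reasoning

**22 to 21.** The C15–O acetate bond is cut last. Acylation of a primary allylic alcohol is reliable, and the ionisable, base-labile allylic acetate then meets no further reagent.

**21 to 19 via 20.** The C13=C14 bond is cut to the methyl ketone 19 and a two-carbon phosphonate unit, and the C15 oxidation level is adjusted from enoate 20. The olefin is remote from the core and its (E) form is the thermodynamically preferred one. The forward steps must give (E) geometry and reduce the new ester without touching the C4 ester.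

**19 to 17 via 18.** These are functional-group changes only: ketal removal and esterification of the C4 acid. The ketal is kept until here because it survives alkyllithium, borane, amide bases and heat.

**17 to 14 (the strategic cut).** The C4–C5 bond is cut and the C1–O bond restored, which turns the carbocyclic acid into lactone 14 carrying the ring-B cyclohexenyl unit on its carbinol carbon. In the forward direction this one disconnection builds the hindered C4 center intramolecularly, sets C4 and C5 together, closes ring A and leaves the olefin at C1=C10. All of this stereochemical information is stored in the single carbinol center C1.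

**14 to 13.** The C4–CH3 bond is cut (lactone enolate methylation). Adding the methyl late allows a symmetrical five-carbon acyl unit to be used, so no regiochemical question arises, and the C4 configuration is irrelevant because C4 is planarised in the Claisen step.

**13 to 11 via 12.** The lactone acyl C–O bond is opened to hydroxy ester 12, and the C1–H bond is traced to enone 11. C1 must be (R) whatever the distant ring-B centers prefer, so a reagent-controlled ketone reduction is required.

**11 to 7 and 8.** The C1–C10 bond is cut into an alkenyl nucleophile at C10 and the acid chloride 8. The alkenyl metal comes from sulfonylhydrazone 7, which can lose a proton only at C5 because C9 is quaternary, so the C10=C5 olefin is regiodefined. Hydrazone 7 is a derivative of ketone 6.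

**6 to 5.** The isopropylidene group of 5 is removed in the forward direction by retro-aldol cleavage. Until then it blocks one α-carbon, so that both alkylations go to the other.

**5 to 2 and 4.** The C9–C11 bond is cut (enolate alkylation with iodide 4, made from bromide 3). The chain is added second because the second electrophile enters trans to the C8 methyl, which is where the chain must sit.

**2 to 1.** The C9–CH3 bond is cut. Pulegone 1 supplies the six carbons of ring B and the C8 stereocenter.

## Alternatives that were turned down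

**Alternative 1:** Ring B is disconnected at C7–C8 and C9–C10 into (E)-2-methylbut-2-enal A1 and (E)-1-(trimethylsilyloxy)buta-1,3-diene A2. A chiral cationic oxazaborolidine Lewis acid would catalyse the Diels–Alder reaction to aldehyde A3.
- For it: C8 and C9 are set together by the catalyst, with the cis-dimethyl relation coming from the dienophile geometry. On this point it is stronger than the substrate-controlled alkylation used here, and either enantiomer is accessible.
- Against it: A1 is a poorly reactive α,β-disubstituted enal, and A3 contains ring B only. The C5=C6 olefin must be removed, the neopentyl aldehyde extended by four carbons, and the C10 oxygen oxidised before ring A can be started.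
- Comparison: it offers no answer to the C4/C5 pair, so it would still need a ring-A construction such as the one chosen here, after a longer path to the ring-B ketone. The chosen route reaches ketone 6 in three steps from 1 and spends its key step on ring A.

**Alternative 2:** The C3–C4 and C5–C10 bonds are cut together. In the forward direction, pulegone is ring-opened to a C6–C9 chain that links a (Z)-2-methylenoate (C4=C5) to a 2-silyloxydiene (C10=C1–C2=C3), and a thermal intramolecular [4+2] cycloaddition gives A4.
- For it: both rings and two C–C bonds form in one step, and the C4 configuration is encoded stereospecifically in the enoate geometry. In bonds and rings per step it is stronger than the chosen route.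
- Against it: ring B is cut open only to be re-formed, and the acyclic precursor needs a geometrically pure trisubstituted (Z)-enoate and a sensitive silyloxydiene next to quaternary C9. The cycloaddition has a trisubstituted dienophile terminus and must control ring-fusion and facial selectivity. A4 then has oxygen at C2, the olefin at C1=C2 and a C10–H stereocenter that is made only to be destroyed, so several redox steps with a risk of olefin migration follow.
- Comparison: the chosen route delivers the olefin directly at C1=C10 with no oxygen to delete.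

**Alternative 3:** The C1=C10 double bond is cut. Low-valent titanium would couple the ring-B C10 ketone with a tethered C1 aldehyde (McMurry coupling) to give A5, and the C4 methyl would be added afterwards.
- For it: the olefin position is unambiguous, and the closure is less strained than a bridged boat. As a ring closure alone it is at least as dependable as the chosen one.
- Against it: the ester must survive low-valent titanium, and the key step sets no stereocenter. C5 has to be installed earlier, α to the ketone and epimerisable, and C4 is made quaternary late by enolate methylation under substrate control.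
- Comparison: it leaves two unlinked stereochemical problems where the chosen route has one chirality-transfer event, at similar step count.

Key step: step 10

## Route

Remark: 2 and 14 are used as epimer mixtures at the one carbon that is planarised in the following step. Compounds 1, 3 and 8 are taken as purchasable.

Step 1
Reactants: 1 (R)-(+)-pulegone
Product: 2 (3R)-2,3-dimethyl-6-(propan-2-ylidene)cyclohexan-1-one
Conditions: LiN(i-Pr)2, THF, −78 °C; MeI, −78 → 0 °C
Reagents that add atoms: iodomethane CI
Why: Kinetic deprotonation of the enone at the α′ CH2 (next to the methyl-bearing carbon) gives the cross-conjugated enolate, which is C-methylated (enolate alkylation); the new center is re-enolised in step 3, so both epimers serve.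

Step 2
Reactants: 3 2-(2-bromoethyl)-2-methyl-1,3-dioxolane
Product: 4 2-(2-iodoethyl)-2-methyl-1,3-dioxolane
Conditions: NaI, NaHCO3 (cat.), acetone, reflux
Reagents that add atoms: sodium iodide [Na+].[I-]
Why: Finkelstein halide exchange, driven by precipitation of NaBr; the bicarbonate keeps traces of acid away from the ketal.

Step 3
Reactants: 2 (3R)-2,3-dimethyl-6-(propan-2-ylidene)cyclohexan-1-one; 4 2-(2-iodoethyl)-2-methyl-1,3-dioxolane
Product: 5 (2S,3R)-2,3-dimethyl-2-[2-(2-methyl-1,3-dioxolan-2-yl)ethyl]-6-(propan-2-ylidene)cyclohexan-1-one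
Conditions: LiN(i-Pr)2, THF, −78 → 0 °C; 4, DMPU, −78 °C → rt
Reagents that add atoms: none
Why: α′-Enolate alkylation; the isopropylidene group blocks the other α-carbon, and the neighbouring C8 methyl sits pseudoaxial to avoid allylic strain with the enolate methyl, so the iodide should enter from the opposite face and set C9 with the chain trans to the C8 methyl and the two methyl groups cis.

Step 4
Reactants: 5 (2S,3R)-2,3-dimethyl-2-[2-(2-methyl-1,3-dioxolan-2-yl)ethyl]-6-(propan-2-ylidene)cyclohexan-1-one
Product: 6 (2S,3R)-2,3-dimethyl-2-[2-(2-methyl-1,3-dioxolan-2-yl)ethyl]cyclohexan-1-one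
Conditions: KOH, H2O–EtOH, reflux, acetone distilled off
Reagents that add atoms: none
Why: Base-mediated retro-aldol cleavage: hydroxide adds to the enone β-carbon and the β-hydroxy ketone fragments to acetone and 6; the ketal is stable to base and neither the quaternary C9 nor C8 can epimerise.

Step 5
Reactants: 6 (2S,3R)-2,3-dimethyl-2-[2-(2-methyl-1,3-dioxolan-2-yl)ethyl]cyclohexan-1-one
Product: 7 N′-[(1E,2S,3R)-2,3-dimethyl-2-[2-(2-methyl-1,3-dioxolan-2-yl)ethyl]cyclohexylidene]-2,4,6-tri(propan-2-yl)benzenesulfonohydrazide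
Conditions: 2,4,6-(i-Pr)3C6H2SO2NHNH2, THF, rt
Reagents that add atoms: 2,4,6-tri(propan-2-yl)benzenesulfonohydrazide CC(C)c1cc(C(C)C)c(c(c1)C(C)C)S(=O)(=O)NN
Why: Hydrazone condensation without added strong acid, so the ketal is safe; the N–N bond should turn away from the quaternary carbon and lie syn to the CH2, as the syn deprotonation of step 6 requires.

Step 6
Reactants: 7 N′-[(1E,2S,3R)-2,3-dimethyl-2-[2-(2-methyl-1,3-dioxolan-2-yl)ethyl]cyclohexylidene]-2,4,6-tri(propan-2-yl)benzenesulfonohydrazide; 8 methyl 5-chloro-5-oxopentanoate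
Product: 11 methyl 5-[(5R,6S)-5,6-dimethyl-6-[2-(2-methyl-1,3-dioxolan-2-yl)ethyl]cyclohex-1-en-1-yl]-5-oxopentanoate, via alkenyllithium 9 (not isolated), via alkenylzinc chloride 10 (not isolated)
Conditions: n-BuLi (2.2 equiv), THF, −78 → 0 °C; ZnCl2, −78 → 0 °C; 8, Pd(PPh3)4 (5 mol %), 0 °C → rt
Reagents that add atoms: n-butyllithium [Li]CCCC (lithium of 9 only); zinc chloride Cl[Zn]Cl (zinc and chloride of 10 only)
Why: Shapiro reaction: the dianion can form only at the C5 CH2 and loses sulfinate and N2 to give the alkenyllithium with the C10=C5 bond regiodefined; transmetalation to zinc and Negishi acylation under zerovalent palladium catalysis should stop at the ketone and leave the methyl ester untouched.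

Step 7
Reactants: 11 methyl 5-[(5R,6S)-5,6-dimethyl-6-[2-(2-methyl-1,3-dioxolan-2-yl)ethyl]cyclohex-1-en-1-yl]-5-oxopentanoate
Product: 12 methyl (5R)-5-[(5R,6S)-5,6-dimethyl-6-[2-(2-methyl-1,3-dioxolan-2-yl)ethyl]cyclohex-1-en-1-yl]-5-hydroxypentanoate
Conditions: (S)-2-methyl-CBS-oxazaborolidine (0.3 equiv), BH3·SMe2, THF, −20 °C; MeOH
Reagents that add atoms: none
Why: Corey–Bakshi–Shibata reduction: the branched alkenyl group acts as the large substituent and the CH2 chain as the small one, so the (S)-catalyst should deliver hydride to give the (R)-carbinol at C1 under reagent control; ester, ketal and the hindered olefin should not react with catalysed borane at this temperature.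

Step 8
Reactants: 12 methyl (5R)-5-[(5R,6S)-5,6-dimethyl-6-[2-(2-methyl-1,3-dioxolan-2-yl)ethyl]cyclohex-1-en-1-yl]-5-hydroxypentanoate
Product: 13 (6R)-6-[(5R,6S)-5,6-dimethyl-6-[2-(2-methyl-1,3-dioxolan-2-yl)ethyl]cyclohex-1-en-1-yl]oxan-2-one
Conditions: PPTS (cat.), toluene, 70 °C, 4 Å molecular sieves
Reagents that add atoms: none
Why: Acid-catalysed lactonisation (intramolecular transesterification) to the six-membered lactone with removal of methanol; the C1–O bond is not broken, so C1 keeps its configuration, and the weak acid in dry toluene should spare the ketal.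

Step 9
Reactants: 13 (6R)-6-[(5R,6S)-5,6-dimethyl-6-[2-(2-methyl-1,3-dioxolan-2-yl)ethyl]cyclohex-1-en-1-yl]oxan-2-one
Product: 14 (3RS,6R)-6-[(5R,6S)-5,6-dimethyl-6-[2-(2-methyl-1,3-dioxolan-2-yl)ethyl]cyclohex-1-en-1-yl]-3-methyloxan-2-one
Conditions: LiN(i-Pr)2, THF, −78 °C; MeI, −78 → −40 °C
Reagents that add atoms: iodomethane CI
Why: Lactone enolate alkylation at the only α-carbon (C4); the epimer ratio is irrelevant because C4 becomes planar in step 10.

Step 10
Reactants: 14 (3RS,6R)-6-[(5R,6S)-5,6-dimethyl-6-[2-(2-methyl-1,3-dioxolan-2-yl)ethyl]cyclohex-1-en-1-yl]-3-methyloxan-2-one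
Product: 17 (1S,5S,6R,8aR)-1,5,6-trimethyl-5-[2-(2-methyl-1,3-dioxolan-2-yl)ethyl]-1,2,3,5,6,7,8,8a-octahydronaphthalene-1-carboxylic acid, via silyl ketene acetal 15 (not isolated), via trimethylsilyl ester 16 (not isolated)
Conditions: LiN(i-Pr)2, Me3SiCl–Et3N, THF, −78 °C → rt; toluene, 110 °C; aq. NaOH, then citric acid to pH 4
Reagents that add atoms: chlorotrimethylsilane C[Si](C)(C)Cl (silyl group of 15 and 16 only)
Why: Deprotonation at C4 and O-silylation give the ketene acetal 15, whose geometry is fixed by the lactone ring. On heating, C4, the carboxyl carbon, O, C1, C10 and C5 undergo a concerted suprafacial [3,3] shift (Ireland–Claisen), the closest known type being the ring contraction of alkenyl-substituted lactone ketene acetals. Because C2–C3 bridges C1 and C4, only a boat (bicyclo[2.2.2]octane-like) transition state is possible; ring A closes as the C4–C5 bond replaces the C1–O bond, the six-membered lactone becoming the six-membered carbocycle with the new C1=C10 bond cis within the ring. At C4 the three ring-bound substituents (carboxyl carbon, C3, C5) are arranged as the counterpart of those at C1 (O, C2, C10), so (1R) is transferred to (4S) with the carboxyl anti to H5. At C5 the new bond arrives on the face from which the C1–O bond departs; for (1R) this is the face opposite the C9 methyl, which is pseudoaxial when the C8 methyl is equatorial, and this gives (5R). The step needs O- over C-silylation (favoured by the fully substituted enolate carbon), a single enolisation site (the lactone has one α-carbon) and one diastereoface, which is fixed by the C1 configuration from step 7. Mild hydrolysis of silyl ester 16 should leave the ketal and the C1=C10 bond in place.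

Step 11
Reactants: 17 (1S,5S,6R,8aR)-1,5,6-trimethyl-5-[2-(2-methyl-1,3-dioxolan-2-yl)ethyl]-1,2,3,5,6,7,8,8a-octahydronaphthalene-1-carboxylic acid
Product: 18 methyl (1S,5S,6R,8aR)-1,5,6-trimethyl-5-[2-(2-methyl-1,3-dioxolan-2-yl)ethyl]-1,2,3,5,6,7,8,8a-octahydronaphthalene-1-carboxylate
Conditions: Me3SiCHN2, MeOH–toluene, 0 °C → rt
Reagents that add atoms: (trimethylsilyl)diazomethane C[Si](C)(C)C=[N+]=[N-]
Why: Esterification by O-alkylation of the carboxylate with a diazoalkane, which is insensitive to the hindrance at quaternary C4 and needs no acid or base that could move the olefin.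

Step 12
Reactants: 18 methyl (1S,5S,6R,8aR)-1,5,6-trimethyl-5-[2-(2-methyl-1,3-dioxolan-2-yl)ethyl]-1,2,3,5,6,7,8,8a-octahydronaphthalene-1-carboxylate
Product: 19 methyl (1S,5S,6R,8aR)-1,5,6-trimethyl-5-(3-oxobutyl)-1,2,3,5,6,7,8,8a-octahydronaphthalene-1-carboxylate
Conditions: PPTS, acetone–H2O, 50 °C
Reagents that add atoms: water O
Why: Mild acid-catalysed ketal hydrolysis; the weak acid should not protonate the trisubstituted C1=C10 bond, so C5 is not endangered.

Step 13
Reactants: 19 methyl (1S,5S,6R,8aR)-1,5,6-trimethyl-5-(3-oxobutyl)-1,2,3,5,6,7,8,8a-octahydronaphthalene-1-carboxylate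
Product: 20 methyl (1S,5S,6R,8aR)-5-[(3E)-5-ethoxy-3-methyl-5-oxopent-3-en-1-yl]-1,5,6-trimethyl-1,2,3,5,6,7,8,8a-octahydronaphthalene-1-carboxylate
Conditions: (EtO)2P(O)CH2CO2Et, NaH, THF, 0 °C → 50 °C
Reagents that add atoms: triethyl phosphonoacetate CCOC(=O)CP(=O)(OCC)OCC
Why: Horner–Wadsworth–Emmons olefination of the methyl ketone; reversible addition should favour the (E)-enoate with the ester trans to the larger CH2 chain, the minor (Z)-isomer to be removed by chromatography; the C4 ester has no α-hydrogen and is too hindered to interfere.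

Step 14
Reactants: 20 methyl (1S,5S,6R,8aR)-5-[(3E)-5-ethoxy-3-methyl-5-oxopent-3-en-1-yl]-1,5,6-trimethyl-1,2,3,5,6,7,8,8a-octahydronaphthalene-1-carboxylate
Product: 21 methyl (1S,5S,6R,8aR)-5-[(3E)-5-hydroxy-3-methylpent-3-en-1-yl]-1,5,6-trimethyl-1,2,3,5,6,7,8,8a-octahydronaphthalene-1-carboxylate
Conditions: i-Bu2AlH (2.2 equiv), CH2Cl2, −78 °C; aq. potassium sodium tartrate
Reagents that add atoms: none
Why: 1,2-Reduction of the unhindered conjugated ethyl ester by the aluminium hydride at low temperature; the α-quaternary, neopentyl C4 methyl ester should react much more slowly and survive with controlled stoichiometry.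

Step 15
Reactants: 21 methyl (1S,5S,6R,8aR)-5-[(3E)-5-hydroxy-3-methylpent-3-en-1-yl]-1,5,6-trimethyl-1,2,3,5,6,7,8,8a-octahydronaphthalene-1-carboxylate
Product: 22 methyl (1S,5S,6R,8aR)-5-[(3E)-5-(acetyloxy)-3-methylpent-3-en-1-yl]-1,5,6-trimethyl-1,2,3,5,6,7,8,8a-octahydronaphthalene-1-carboxylate
Conditions: Ac2O, pyridine, DMAP (cat.), CH2Cl2, 0 °C → rt
Reagents that add atoms: acetic anhydride CC(=O)OC(C)=O
Why: DMAP-catalysed acylation of the primary allylic alcohol; nothing else in the molecule reacts.

## Compound list

1 | (R)-(+)-pulegone, (5R)-5-methyl-2-(propan-2-ylidene)cyclohexan-1-one | C[C@@H]1CCC(=C(C)C)C(=O)C1 | starting material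
2 | (3R)-2,3-dimethyl-6-(propan-2-ylidene)cyclohexan-1-one (both C2 epimers) | O=C1C(=C(C)C)CC[C@@H](C)C1C | intermediate
3 | 2-(2-bromoethyl)-2-methyl-1,3-dioxolane | CC1(CCBr)OCCO1 | starting material
4 | 2-(2-iodoethyl)-2-methyl-1,3-dioxolane | CC1(CCI)OCCO1 | intermediate
5 | (2S,3R)-2,3-dimethyl-2-[2-(2-methyl-1,3-dioxolan-2-yl)ethyl]-6-(propan-2-ylidene)cyclohexan-1-one | O=C1C(=C(C)C)CC[C@@H](C)[C@]1(C)CCC2(C)OCCO2 | intermediate
6 | (2S,3R)-2,3-dimethyl-2-[2-(2-methyl-1,3-dioxolan-2-yl)ethyl]cyclohexan-1-one | O=C1CCC[C@@H](C)[C@]1(C)CCC2(C)OCCO2 | intermediate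
7 | N′-[(1E,2S,3R)-2,3-dimethyl-2-[2-(2-methyl-1,3-dioxolan-2-yl)ethyl]cyclohexylidene]-2,4,6-tri(propan-2-yl)benzenesulfonohydrazide | CC(C)c1cc(C(C)C)c(c(c1)C(C)C)S(=O)(=O)N/N=C1\CCC[C@@H](C)[C@]1(C)CCC2(C)OCCO2 | intermediate
8 | methyl 5-chloro-5-oxopentanoate | COC(=O)CCCC(Cl)=O | starting material
9 | [(5R,6S)-5,6-dimethyl-6-[2-(2-methyl-1,3-dioxolan-2-yl)ethyl]cyclohex-1-en-1-yl]lithium | [Li]C1=CCC[C@@H](C)[C@]1(C)CCC2(C)OCCO2 | intermediate (not isolated)
10 | chlorido[(5R,6S)-5,6-dimethyl-6-[2-(2-methyl-1,3-dioxolan-2-yl)ethyl]cyclohex-1-en-1-yl]zinc | Cl[Zn]C1=CCC[C@@H](C)[C@]1(C)CCC2(C)OCCO2 | intermediate (not isolated)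
11 | methyl 5-[(5R,6S)-5,6-dimethyl-6-[2-(2-methyl-1,3-dioxolan-2-yl)ethyl]cyclohex-1-en-1-yl]-5-oxopentanoate | COC(=O)CCCC(=O)C1=CCC[C@@H](C)[C@]1(C)CCC2(C)OCCO2 | intermediate
12 | methyl (5R)-5-[(5R,6S)-5,6-dimethyl-6-[2-(2-methyl-1,3-dioxolan-2-yl)ethyl]cyclohex-1-en-1-yl]-5-hydroxypentanoate | COC(=O)CCC[C@@H](O)C1=CCC[C@@H](C)[C@]1(C)CCC2(C)OCCO2 | intermediate
13 | (6R)-6-[(5R,6S)-5,6-dimethyl-6-[2-(2-methyl-1,3-dioxolan-2-yl)ethyl]cyclohex-1-en-1-yl]oxan-2-one | O=C1O[C@H](CCC1)C2=CCC[C@@H](C)[C@]2(C)CCC3(C)OCCO3 | intermediate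
14 | (3RS,6R)-6-[(5R,6S)-5,6-dimethyl-6-[2-(2-methyl-1,3-dioxolan-2-yl)ethyl]cyclohex-1-en-1-yl]-3-methyloxan-2-one (both C3 epimers) | O=C1O[C@H](CCC1C)C2=CCC[C@@H](C)[C@]2(C)CCC3(C)OCCO3 | intermediate
15 | {[(2R)-2-[(5R,6S)-5,6-dimethyl-6-[2-(2-methyl-1,3-dioxolan-2-yl)ethyl]cyclohex-1-en-1-yl]-5-methyl-3,4-dihydro-2H-pyran-6-yl]oxy}trimethylsilane | C[Si](C)(C)OC1=C(C)CC[C@@H](O1)C2=CCC[C@@H](C)[C@]2(C)CCC3(C)OCCO3 | intermediate (not isolated)
16 | trimethylsilyl (1S,5S,6R,8aR)-1,5,6-trimethyl-5-[2-(2-methyl-1,3-dioxolan-2-yl)ethyl]-1,2,3,5,6,7,8,8a-octahydronaphthalene-1-carboxylate | C[Si](C)(C)OC(=O)[C@@]1(C)CCC=C2[C@H]1CC[C@@H](C)[C@]2(C)CCC3(C)OCCO3 | intermediate (not isolated)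
17 | (1S,5S,6R,8aR)-1,5,6-trimethyl-5-[2-(2-methyl-1,3-dioxolan-2-yl)ethyl]-1,2,3,5,6,7,8,8a-octahydronaphthalene-1-carboxylic acid | OC(=O)[C@@]1(C)CCC=C2[C@H]1CC[C@@H](C)[C@]2(C)CCC3(C)OCCO3 | intermediate
18 | methyl (1S,5S,6R,8aR)-1,5,6-trimethyl-5-[2-(2-methyl-1,3-dioxolan-2-yl)ethyl]-1,2,3,5,6,7,8,8a-octahydronaphthalene-1-carboxylate | COC(=O)[C@@]1(C)CCC=C2[C@H]1CC[C@@H](C)[C@]2(C)CCC3(C)OCCO3 | intermediate
19 | methyl (1S,5S,6R,8aR)-1,5,6-trimethyl-5-(3-oxobutyl)-1,2,3,5,6,7,8,8a-octahydronaphthalene-1-carboxylate | COC(=O)[C@@]1(C)CCC=C2[C@H]1CC[C@@H](C)[C@]2(C)CCC(C)=O | intermediate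
20 | methyl (1S,5S,6R,8aR)-5-[(3E)-5-ethoxy-3-methyl-5-oxopent-3-en-1-yl]-1,5,6-trimethyl-1,2,3,5,6,7,8,8a-octahydronaphthalene-1-carboxylate | COC(=O)[C@@]1(C)CCC=C2[C@H]1CC[C@@H](C)[C@]2(C)CC/C(C)=C/C(=O)OCC | intermediate
21 | methyl (1S,5S,6R,8aR)-5-[(3E)-5-hydroxy-3-methylpent-3-en-1-yl]-1,5,6-trimethyl-1,2,3,5,6,7,8,8a-octahydronaphthalene-1-carboxylate | COC(=O)[C@@]1(C)CCC=C2[C@H]1CC[C@@H](C)[C@]2(C)CC/C(C)=C/CO | intermediate
22 | methyl (1S,5S,6R,8aR)-5-[(3E)-5-(acetyloxy)-3-methylpent-3-en-1-yl]-1,5,6-trimethyl-1,2,3,5,6,7,8,8a-octahydronaphthalene-1-carboxylate | COC(=O)[C@@]1(C)CCC=C2[C@H]1CC[C@@H](C)[C@]2(C)CC/C(C)=C/COC(C)=O | target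

## Step count and least certain steps

Total: 15 steps. Longest linear sequence: 14 steps (steps 1 and 3–15, from 1).

**Step 10 (key step).** The bridged boat transition state is crowded where the silyloxy-bearing carbon lies over C10 next to quaternary C9. The rearrangement may therefore be slower than hydrolytic or thermal breakdown of the ketene acetal, or than ionisation of the allylic C1–O bond followed by elimination. Fallback, from 6 to 18: ketone 6 is converted with KN(SiMe3)2 and PhNTf2 into (5R,6S)-5,6-dimethyl-6-[2-(2-methyl-1,3-dioxolan-2-yl)ethyl]cyclohex-1-en-1-yl trifluoromethanesulfonate F1. Stille coupling with tributyl(vinyl)stannane (Pd(PPh3)4, LiCl, THF) gives the diene 2-{2-[(1S,6R)-2-ethenyl-1,6-dimethylcyclohex-2-en-1-yl]ethyl}-2-methyl-1,3-dioxolane F2. A thermal Diels–Alder reaction of F2 with methyl methacrylate (toluene, sealed tube) forms the C4–C5 and C2–C3 bonds with the expected "ortho" regiochemistry and returns to the route at 18. Stereocontrol would then rest on the endo preference of the ester and on shielding by the C9 methyl, so isomers might have to be separated.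

**Step 3.** Three processes may compete with C-alkylation of the hindered enolate: elimination of HI from the iodide, deprotonation at the γ-positions of the enone, and incomplete facial selectivity at C9. The retro-aldol cleavage of step 4 may also be slow on so hindered an enone. Fallback, from 2 to 6 (it bypasses steps 3 and 4): aqueous HCl at reflux cleaves the isopropylidene group of 2 by acid retro-aldol reaction to (3R)-2,3-dimethylcyclohexan-1-one F3. Me3SiCl and Et3N in DMF at 130 °C give the more substituted silyl enol ether trimethyl{[(3R)-2,3-dimethylcyclohex-1-en-1-yl]oxy}silane F4. Mukaiyama–Michael addition of F4 to but-3-en-2-one (TiCl4, CH2Cl2, −78 °C), again anti to the C8 methyl, gives (2S,3R)-2,3-dimethyl-2-(3-oxobutyl)cyclohexan-1-one F5. Selective ketalisation of the side-chain ketone of F5 (ethane-1,2-diol, PPTS, benzene, water removal), with the α-quaternary ring ketone left free, returns to 6.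

**Step 6.** Transmetalation and acyl transfer at an alkenyl carbon flanked by a quaternary center may be sluggish, so that protonation of the alkenyl metal or ketene formation from the acid chloride takes over. Fallback, from 7 to 11: the alkenyllithium 9 generated from 7 is trapped at −78 °C with methyl 5-oxopentanoate to give methyl (5RS)-5-[(5R,6S)-5,6-dimethyl-6-[2-(2-methyl-1,3-dioxolan-2-yl)ethyl]cyclohex-1-en-1-yl]-5-hydroxypentanoate F6. Oxidation of F6 with Dess–Martin periodinane returns to 11.

**Step 7.** The twisted, hindered enone may bind the catalyst poorly, which would give slow reduction and poor facial selectivity, or uncatalysed borane reduction. Fallback, from 11 to 13: Luche reduction (NaBH4, CeCl3, MeOH) gives 12 together with its epimer methyl (5S)-5-[(5R,6S)-5,6-dimethyl-6-[2-(2-methyl-1,3-dioxolan-2-yl)ethyl]cyclohex-1-en-1-yl]-5-hydroxypentanoate F7. Lactonisation as in step 8 gives 13 and (6S)-6-[(5R,6S)-5,6-dimethyl-6-[2-(2-methyl-1,3-dioxolan-2-yl)ethyl]cyclohex-1-en-1-yl]oxan-2-one F8, which are separated by chromatography. F8 is saponified (LiOH, THF–H2O) to (5S)-5-[(5R,6S)-5,6-dimethyl-6-[2-(2-methyl-1,3-dioxolan-2-yl)ethyl]cyclohex-1-en-1-yl]-5-hydroxypentanoic acid F9. Mitsunobu lactonisation of F9 (PPh3, diisopropyl azodicarboxylate) closes the ring with inversion at C1 and returns to 13.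

**Step 13.** Olefination of a methyl ketone may give incomplete (E)/(Z) selectivity, and the isomers may be hard to separate. Fallback, from 19 to 21 (it bypasses 20 and step 14): LiN(i-Pr)2 and ClP(O)(OEt)2, followed by two further equivalents of LiN(i-Pr)2, convert the methyl ketone through its terminal enol phosphate into the alkyne methyl (1S,5S,6R,8aR)-5-(but-3-yn-1-yl)-1,5,6-trimethyl-1,2,3,5,6,7,8,8a-octahydronaphthalene-1-carboxylate F10. Zirconium-catalysed carboalumination of F10 (Me3Al, Cp2ZrCl2, CH2Cl2) and trapping of the alkenylalane with paraformaldehyde should give the (E)-allylic alcohol 21 directly, since the syn addition fixes the geometry.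

**Step 14.** Over-reduction may reach the C4 methyl ester if the difference in rate between the two esters is smaller than expected. Fallback, from 20 to 21: LiOH (THF–MeOH–H2O, rt) should saponify only the unhindered conjugated ethyl ester, giving (2E)-5-[(1S,2R,4aR,5S)-5-(methoxycarbonyl)-1,2,5-trimethyl-1,2,3,4,4a,5,6,7-octahydronaphthalen-1-yl]-3-methylpent-2-enoic acid F11. Activation of F11 as the mixed anhydride (ClCO2Et, Et3N, THF, −10 °C) and reduction with NaBH4, which does not touch the hindered ester, returns to 21.

## Further compounds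

F1 | step 10 | (5R,6S)-5,6-dimethyl-6-[2-(2-methyl-1,3-dioxolan-2-yl)ethyl]cyclohex-1-en-1-yl trifluoromethanesulfonate | O=S(=O)(OC1=CCC[C@@H](C)[C@]1(C)CCC2(C)OCCO2)C(F)(F)F
F2 | step 10 | 2-{2-[(1S,6R)-2-ethenyl-1,6-dimethylcyclohex-2-en-1-yl]ethyl}-2-methyl-1,3-dioxolane | C=CC1=CCC[C@@H](C)[C@]1(C)CCC2(C)OCCO2
F3 | step 3 | (3R)-2,3-dimethylcyclohexan-1-one (both C2 epimers) | O=C1CCC[C@@H](C)C1C
F4 | step 3 | trimethyl{[(3R)-2,3-dimethylcyclohex-1-en-1-yl]oxy}silane | C[Si](C)(C)OC1=C(C)[C@H](C)CCC1
F5 | step 3 | (2S,3R)-2,3-dimethyl-2-(3-oxobutyl)cyclohexan-1-one | O=C1CCC[C@@H](C)[C@]1(C)CCC(C)=O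
F6 | step 6 | methyl (5RS)-5-[(5R,6S)-5,6-dimethyl-6-[2-(2-methyl-1,3-dioxolan-2-yl)ethyl]cyclohex-1-en-1-yl]-5-hydroxypentanoate | COC(=O)CCCC(O)C1=CCC[C@@H](C)[C@]1(C)CCC2(C)OCCO2
F7 | step 7 | methyl (5S)-5-[(5R,6S)-5,6-dimethyl-6-[2-(2-methyl-1,3-dioxolan-2-yl)ethyl]cyclohex-1-en-1-yl]-5-hydroxypentanoate | COC(=O)CCC[C@H](O)C1=CCC[C@@H](C)[C@]1(C)CCC2(C)OCCO2
F8 | step 7 | (6S)-6-[(5R,6S)-5,6-dimethyl-6-[2-(2-methyl-1,3-dioxolan-2-yl)ethyl]cyclohex-1-en-1-yl]oxan-2-one | O=C1O[C@@H](CCC1)C2=CCC[C@@H](C)[C@]2(C)CCC3(C)OCCO3
F9 | step 7 | (5S)-5-[(5R,6S)-5,6-dimethyl-6-[2-(2-methyl-1,3-dioxolan-2-yl)ethyl]cyclohex-1-en-1-yl]-5-hydroxypentanoic acid | OC(=O)CCC[C@H](O)C1=CCC[C@@H](C)[C@]1(C)CCC2(C)OCCO2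
F10 | step 13 | methyl (1S,5S,6R,8aR)-5-(but-3-yn-1-yl)-1,5,6-trimethyl-1,2,3,5,6,7,8,8a-octahydronaphthalene-1-carboxylate | COC(=O)[C@@]1(C)CCC=C2[C@H]1CC[C@@H](C)[C@]2(C)CCC#C
F11 | step 14 | (2E)-5-[(1S,2R,4aR,5S)-5-(methoxycarbonyl)-1,2,5-trimethyl-1,2,3,4,4a,5,6,7-octahydronaphthalen-1-yl]-3-methylpent-2-enoic acid | COC(=O)[C@@]1(C)CCC=C2[C@H]1CC[C@@H](C)[C@]2(C)CC/C(C)=C/C(O)=O
A1 | alternative 1 | (E)-2-methylbut-2-enal | C/C=C(\C)C=O
A2 | alternative 1 | (E)-1-(trimethylsilyloxy)buta-1,3-diene | C=C/C=C/O[Si](C)(C)C
A3 | alternative 1 | (1S,2R,6R)-1,6-dimethyl-2-[(trimethylsilyl)oxy]cyclohex-3-ene-1-carbaldehyde | O=C[C@]1(C)[C@H](O[Si](C)(C)C)C=CC[C@H]1C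
A4 | alternative 2 | methyl (1S,4aR,5S,6R,8aR)-3-[(tert-butyldimethylsilyl)oxy]-1,5,6-trimethyl-5-[2-(2-methyl-1,3-dioxolan-2-yl)ethyl]-1,2,4a,5,6,7,8,8a-octahydronaphthalene-1-carboxylate | COC(=O)[C@@]1(C)CC(O[Si](C)(C)C(C)(C)C)=C[C@H]2[C@H]1CC[C@@H](C)[C@]2(C)CCC3(C)OCCO3
A5 | alternative 3 | methyl (1S,5S,6R,8aS)-5,6-dimethyl-5-[2-(2-methyl-1,3-dioxolan-2-yl)ethyl]-1,2,3,5,6,7,8,8a-octahydronaphthalene-1-carboxylate | COC(=O)[C@H]1CCC=C2[C@H]1CC[C@@H](C)[C@]2(C)CCC3(C)OCCO3
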